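**Retrosynthetic overview**
1. Target ⇒ global desilylation, Lindlar semireduction and C7–O acylation: a C7-hydroxy nonanolide plus (R)-4-silyloxyoct-2-ynoic acid (from pentanal and methyl propiolate).
2. The only ring, the nine-membered lactone, is closed once and late, by lactonization of the C1 acid onto C8-OH after the acyclic stereo-array is complete.
3. C2–C3 comes from an Evans syn aldol on a C3 aldehyde; C6–C7 and the C5 carbinol come from a Z-boron-enolate aldol of a C5 ethyl ketone with (S)-O-benzyl-lactaldehyde followed by in situ 1,3-syn reduction.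
4. Key C4–C5 bond: propanal is turned by a chiral triazolylidene into a propanoyl-anion equivalent (Breslow intermediate) that adds to the ketone carbon of ethyl pyruvate, setting the tertiary carbinol C4 in step 1.
5. Stereocontrol: C4 catalyst; C8 lactate pool; C6/C7 Zimmerman–Traxler plus Felkin/Cornforth; C5 aldolate-directed; C2/C3 auxiliary; C4′ Zn-ProPhenol.

Assumption: numbering follows the lactone (C1 = ring C=O, C8 = ring O–CH, C9 = its methyl; side chain C1′–C8′), the step 1 catalyst is defined as the enantiomer that gives 4, and the facial sense of the step 14 catalyst is as written; the antipodal catalyst is used if it is reversed.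

**Route**

Step 1
Reactants: 1 propanal; 2 ethyl pyruvate
Product: 4 ethyl (R)-2-hydroxy-2-methyl-3-oxopentanoate, via Breslow intermediate 3 (not isolated)
Conditions: 5-benzyl-2-(C6F5)-6,7-dihydro-5H-pyrrolo[2,1-c][1,2,4]triazol-2-ium BF4 (10 mol %, of the handedness that gives the R carbinol), i-Pr2NEt, 4 Å MS, CH2Cl2, rt, 1 in excess
Reagents that add atoms: none
Why: The carbene converts 1 into enaminol 3, a propanoyl-anion equivalent that attacks the activated ketone carbon of 2 (C4–C5 bond) rather than a second aldehyde, and the chiral N-C6F5 carbene shields one ketone face so that C4 forms as (R); NHC-catalysed enantioselective aldehyde–α-ketoester cross-benzoin reaction.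

Step 2
Reactants: 4 ethyl (R)-2-hydroxy-2-methyl-3-oxopentanoate
Product: 5 ethyl (R)-2-methyl-3-oxo-2-[(triethylsilyl)oxy]pentanoate
Conditions: TESOTf, 2,6-lutidine, CH2Cl2, −78 → 0 °C
Reagents that add atoms: triethylsilyl trifluoromethanesulfonate, CC[Si](CC)(CC)OS(=O)(=O)C(F)(F)F
Why: The silyl triflate silylates the hindered tertiary carbinol without touching C4, masking it for the boron chemistry; O-silylation.

Step 3
Reactants: 6 ethyl (S)-lactate
Product: 7 ethyl (S)-2-(benzyloxy)propanoate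
Conditions: BnOC(=NH)CCl3, TfOH (cat.), cyclohexane/CH2Cl2, rt
Reagents that add atoms: benzyl 2,2,2-trichloroacetimidate, N=C(OCc1ccccc1)C(Cl)(Cl)Cl
Why: Acid-catalysed imidate benzylation is non-basic, so the lactate stereocenter (future C8) is not racemised; trichloroacetimidate O-benzylation.

Step 4
Reactants: 7 ethyl (S)-2-(benzyloxy)propanoate
Product: 9 (S)-2-(benzyloxy)propanal, via aluminium hemiacetal 8 (not isolated)
Conditions: DIBAL-H, CH2Cl2, −78 °C; MeOH, Rochelle salt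
Reagents that add atoms: none
Why: The chelated tetrahedral aluminate 8 is stable at −78 °C and collapses to the aldehyde only on work-up, with C8 untouched; DIBAL half-reduction of an α-alkoxy ester.

Step 5
Reactants: 5 ethyl (R)-2-methyl-3-oxo-2-[(triethylsilyl)oxy]pentanoate; 9 (S)-2-(benzyloxy)propanal
Product: 12 ethyl (2R,3S,4R,5R,6S)-6-(benzyloxy)-3,5-dihydroxy-2,4-dimethyl-2-[(triethylsilyl)oxy]heptanoate, via Z-boron enolate 10 (not isolated), via boron aldolate 11 (not isolated)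
Conditions: n-Bu2BOTf, i-Pr2NEt, CH2Cl2, −78 → 0 °C; 9, −78 °C; LiBH4 (THF), −78 °C; pH 7 buffer, MeOH, H2O2, 0 °C
Reagents that add atoms: none
Why: The Z(O)-enolate 10 adds through a chair transition state to the Felkin/Cornforth face of the α-benzyloxy aldehyde (6,7-syn, 7,8-anti), LiBH4 then reduces the chelated aldolate 11 to the 5,7-syn diol, and the minor C4 epimer carried from step 1 is removed here as a diastereomer; boron aldol reaction with in situ aldolate-directed 1,3-syn reduction.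

Step 6
Reactants: 12 ethyl (2R,3S,4R,5R,6S)-6-(benzyloxy)-3,5-dihydroxy-2,4-dimethyl-2-[(triethylsilyl)oxy]heptanoate
Product: 13 ethyl (2R,3S,4R,5R,6S)-6-(benzyloxy)-2,4-dimethyl-2,3,5-tris[(triethylsilyl)oxy]heptanoate
Conditions: TESOTf (3 equiv), 2,6-lutidine, CH2Cl2, −78 → 0 °C
Reagents that add atoms: triethylsilyl trifluoromethanesulfonate, CC[Si](CC)(CC)OS(=O)(=O)C(F)(F)F
Why: The triflate is reactive enough to silylate both the neopentylic C5-OH and C7-OH, which also prevents δ-lactonization of C7-OH onto the ester; exhaustive O-silylation.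

Step 7
Reactants: 13 ethyl (2R,3S,4R,5R,6S)-6-(benzyloxy)-2,4-dimethyl-2,3,5-tris[(triethylsilyl)oxy]heptanoate
Product: 15 (2R,3S,4R,5R,6S)-6-(benzyloxy)-2,4-dimethyl-2,3,5-tris[(triethylsilyl)oxy]heptanal, via aluminium hemiacetal 14 (not isolated)
Conditions: DIBAL-H, CH2Cl2, −78 °C; MeOH, Rochelle salt
Reagents that add atoms: none
Why: The α-silyloxy, α-quaternary ester gives a persistent tetrahedral aluminate and cannot enolise, so reduction stops at the C3 aldehyde; DIBAL half-reduction.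

Step 8
Reactants: 15 (2R,3S,4R,5R,6S)-6-(benzyloxy)-2,4-dimethyl-2,3,5-tris[(triethylsilyl)oxy]heptanal; 16 (R)-4-benzyl-3-propanoyl-1,3-oxazolidin-2-one
Product: 19 (R)-4-benzyl-3-[(2R,3R,4S,5S,6R,7R,8S)-8-(benzyloxy)-3-hydroxy-2,4,6-trimethyl-4,5,7-tris[(triethylsilyl)oxy]nonanoyl]-1,3-oxazolidin-2-one, via Z-boron enolate 17 (not isolated), via boron aldolate 18 (not isolated)
Conditions: 16 (2 equiv), n-Bu2BOTf, i-Pr2NEt, CH2Cl2, 0 °C; 15, −78 → 0 °C; pH 7 buffer, MeOH, H2O2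
Reagents that add atoms: none
Why: The Z-enolate 17 of the (R)-benzyl auxiliary reacts through the dipole-minimised chair transition state and overrides the aldehyde's bias to give the (2R,3R) syn aldol; Evans syn aldol reaction.

Step 9
Reactants: 19 (R)-4-benzyl-3-[(2R,3R,4S,5S,6R,7R,8S)-8-(benzyloxy)-3-hydroxy-2,4,6-trimethyl-4,5,7-tris[(triethylsilyl)oxy]nonanoyl]-1,3-oxazolidin-2-one
Product: 21 (2R,3R,4S,5S,6R,7R,8S)-8-(benzyloxy)-3-hydroxy-2,4,6-trimethyl-4,5,7-tris[(triethylsilyl)oxy]nonanoic acid, via peroxy acid 20 (not isolated)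
Conditions: LiOH, H2O2, THF/H2O, 0 °C; aq. Na2SO3; NaHSO4 to pH 4
Reagents that add atoms: hydrogen peroxide (as LiOOH, supplies the acid OH oxygen), OO
Why: Hydroperoxide attacks the exocyclic imide carbonyl selectively, fastest while C3-OH is still free, without epimerising C2, and sulfite reduces peracid 20 to the acid; LiOOH auxiliary cleavage.

Step 10
Reactants: 21 (2R,3R,4S,5S,6R,7R,8S)-8-(benzyloxy)-3-hydroxy-2,4,6-trimethyl-4,5,7-tris[(triethylsilyl)oxy]nonanoic acid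
Product: 23 (2R,3R,4R,5S,6R,7R,8S)-8-(benzyloxy)-2,4,6-trimethyl-3,4,5,7-tetrakis[(triethylsilyl)oxy]nonanoic acid, via silyl ester 22 (not isolated)
Conditions: TESOTf (3 equiv), 2,6-lutidine, CH2Cl2, −78 → 0 °C; then pH 7 buffer/THF, rt
Reagents that add atoms: triethylsilyl trifluoromethanesulfonate, CC[Si](CC)(CC)OS(=O)(=O)C(F)(F)F
Why: The triflate silylates C3-OH and the carboxyl, and the labile silyl ester 22 hydrolyses on aqueous work-up, so C3-OH cannot form a β-lactone during ring closure; O-silylation with selective silyl ester hydrolysis.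

Step 11
Reactants: 23 (2R,3R,4R,5S,6R,7R,8S)-8-(benzyloxy)-2,4,6-trimethyl-3,4,5,7-tetrakis[(triethylsilyl)oxy]nonanoic acid
Product: 24 (2R,3R,4R,5S,6R,7R,8S)-8-hydroxy-2,4,6-trimethyl-3,4,5,7-tetrakis[(triethylsilyl)oxy]nonanoic acid
Conditions: H2 (1 atm), 10% Pd/C, EtOAc, rt
Reagents that add atoms: none
Why: Neutral hydrogenolysis in EtOAc cleaves only the benzyl ether and leaves the TES ethers, freeing C8-OH as the single hydroxyl; catalytic hydrogenolysis.

Step 12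
Reactants: 24 (2R,3R,4R,5S,6R,7R,8S)-8-hydroxy-2,4,6-trimethyl-3,4,5,7-tetrakis[(triethylsilyl)oxy]nonanoic acid
Product: 26 (3R,4R,5R,6S,7R,8R,9S)-3,5,7,9-tetramethyl-4,5,6,8-tetrakis[(triethylsilyl)oxy]oxonan-2-one, via mixed anhydride 25 (not isolated)
Conditions: MNBA (1.5 equiv), DMAP (6 equiv), CH2Cl2 (1 mM), rt, syringe-pump addition of 24
Reagents that add atoms: none
Why: MNBA forms mixed anhydride 25 at the aliphatic carboxyl and DMAP delivers the acyl group to the only free hydroxyl (C8-OH) under high dilution, closing the nine-membered ring with retention at C8; Shiina macrolactonization.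

Step 13
Reactants: 26 (3R,4R,5R,6S,7R,8R,9S)-3,5,7,9-tetramethyl-4,5,6,8-tetrakis[(triethylsilyl)oxy]oxonan-2-one
Product: 27 (3R,4R,5R,6S,7R,8R,9S)-8-hydroxy-3,5,7,9-tetramethyl-4,5,6-tris[(triethylsilyl)oxy]oxonan-2-one
Conditions: HF·pyridine, excess pyridine, THF, −10 → 0 °C, stopped at mono-desilylation
Reagents that add atoms: none
Why: C7-OTES is the only silyl ether not flanked by the fully substituted C4 (C3- and C5-OTES are neopentylic, C4-OTES is tertiary), so fluoride removes it first; sterically controlled selective desilylation.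

Step 14
Reactants: 28 pentanal; 29 methyl propiolate
Product: 31 methyl (R)-4-hydroxyoct-2-ynoate, via zinc acetylide 30 (not isolated)
Conditions: (S,S)-ProPhenol (20 mol %), Me2Zn (3 equiv), Ph3P=O (40 mol %), toluene, 0–4 °C
Reagents that add atoms: none
Why: Me2Zn metalates the propiolate to alkynylzinc 30, which the dinuclear zinc–ProPhenol complex delivers to one face of pentanal to set C4′ as (R); Zn-ProPhenol asymmetric alkynylation.

Step 15
Reactants: 31 methyl (R)-4-hydroxyoct-2-ynoate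
Product: 32 methyl (R)-4-[(triethylsilyl)oxy]oct-2-ynoate
Conditions: TESCl, imidazole, DMF, 0 °C → rt
Reagents that add atoms: chlorotriethylsilane, CC[Si](Cl)(CC)CC
Why: Silylation of the propargylic alcohol leaves C4′ untouched and blocks self-esterification and later butenolide formation; O-silylation.

Step 16
Reactants: 32 methyl (R)-4-[(triethylsilyl)oxy]oct-2-ynoate
Product: 33 (R)-4-[(triethylsilyl)oxy]oct-2-ynoic acid
Conditions: LiOH, THF/H2O, 0 °C; NaHSO4 to pH 4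
Reagents that add atoms: lithium hydroxide (hydroxide oxygen becomes the acid OH), [Li+].[OH-]
Why: Cold hydroxide cleaves the unhindered methyl ester faster than it adds to the ynoate or removes the secondary TES ether; saponification.

Step 17
Reactants: 27 (3R,4R,5R,6S,7R,8R,9S)-8-hydroxy-3,5,7,9-tetramethyl-4,5,6-tris[(triethylsilyl)oxy]oxonan-2-one; 33 (R)-4-[(triethylsilyl)oxy]oct-2-ynoic acid
Product: 35 (3R,4R,5R,6S,7R,8R,9S)-3,5,7,9-tetramethyl-2-oxo-4,5,6-tris[(triethylsilyl)oxy]oxonan-8-yl (R)-4-[(triethylsilyl)oxy]oct-2-ynoate, via O-acylisourea 34 (not isolated)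
Conditions: DIC, DMAP (0.2 equiv), CH2Cl2, −20 → 0 °C
Reagents that add atoms: none
Why: The carbodiimide-activated ynoic acid acylates the only free hydroxyl (C7-OH) with retention, and an alkynoic acid cannot undergo the Z/E scrambling a Z-enoic acid would risk; Steglich esterification.

Step 18
Reactants: 35 (3R,4R,5R,6S,7R,8R,9S)-3,5,7,9-tetramethyl-2-oxo-4,5,6-tris[(triethylsilyl)oxy]oxonan-8-yl (R)-4-[(triethylsilyl)oxy]oct-2-ynoate
Product: 36 (3R,4R,5R,6S,7R,8R,9S)-3,5,7,9-tetramethyl-2-oxo-4,5,6-tris[(triethylsilyl)oxy]oxonan-8-yl (R,Z)-4-[(triethylsilyl)oxy]oct-2-enoate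
Conditions: H2 (1 atm), Lindlar catalyst, quinoline, EtOAc, rt
Reagents that add atoms: none
Why: Syn delivery of H2 on the poisoned palladium surface gives only the Z-enoate and stops at the alkene; Lindlar semihydrogenation.

Step 19
Reactants: 36 (3R,4R,5R,6S,7R,8R,9S)-3,5,7,9-tetramethyl-2-oxo-4,5,6-tris[(triethylsilyl)oxy]oxonan-8-yl (R,Z)-4-[(triethylsilyl)oxy]oct-2-enoate
Product: 37 (3R,4R,5R,6S,7S,8R,9S)-4,5,6-trihydroxy-3,5,7,9-tetramethyl-2-oxooxonan-8-yl (2Z,4R)-4-hydroxyoct-2-enoate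
Conditions: HF·pyridine, pyridine, THF, 0 °C → rt; cold NaHCO3 quench, buffered silica
Reagents that add atoms: none
Why: Buffered fluoride removes all four TES ethers under near-neutral conditions, avoiding transannular translactonization and butenolide formation from the Z-γ-hydroxy enoate; global desilylation.

**Compound list**
1 | propanal | CCC=O | starting material
2 | ethyl pyruvate | CCOC(=O)C(C)=O | starting material
3 | Breslow intermediate, 1-[5-benzyl-2-(pentafluorophenyl)-6,7-dihydro-2H-pyrrolo[2,1-c][1,2,4]triazol-3(5H)-ylidene]propan-1-ol (catalyst stereochemistry not shown) | CCC(O)=C1N(c2c(F)c(F)c(F)c(F)c2F)N=C2CCC(Cc3ccccc3)N12 | intermediate (not isolated)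
4 | ethyl (R)-2-hydroxy-2-methyl-3-oxopentanoate | CCOC(=O)[C@](C)(O)C(=O)CC | intermediate
5 | ethyl (R)-2-methyl-3-oxo-2-[(triethylsilyl)oxy]pentanoate | CCOC(=O)[C@](C)(O[Si](CC)(CC)CC)C(=O)CC | intermediate
6 | ethyl (S)-lactate | CCOC(=O)[C@@H](O)C | starting material
7 | ethyl (S)-2-(benzyloxy)propanoate | CCOC(=O)[C@@H](OCc1ccccc1)C | intermediate
8 | diisobutylaluminium ethyl hemiacetal of 9 | CCOC(O[Al](CC(C)C)CC(C)C)[C@@H](OCc1ccccc1)C | intermediate (not isolated)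
9 | (S)-2-(benzyloxy)propanal | O=C[C@@H](OCc1ccccc1)C | intermediate
10 | ethyl (2R,3Z)-3-[(dibutylboranyl)oxy]-2-methyl-2-[(triethylsilyl)oxy]pent-3-enoate | CCOC(=O)[C@](C)(O[Si](CC)(CC)CC)/C(OB(CCCC)CCCC)=C/C | intermediate (not isolated)
11 | ethyl (2R,4R,5R,6S)-6-(benzyloxy)-5-[(dibutylboranyl)oxy]-2,4-dimethyl-3-oxo-2-[(triethylsilyl)oxy]heptanoate | CCOC(=O)[C@](C)(O[Si](CC)(CC)CC)C(=O)[C@H](C)[C@@H](OB(CCCC)CCCC)[C@@H](OCc1ccccc1)C | intermediate (not isolated)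
12 | ethyl (2R,3S,4R,5R,6S)-6-(benzyloxy)-3,5-dihydroxy-2,4-dimethyl-2-[(triethylsilyl)oxy]heptanoate | CCOC(=O)[C@](C)(O[Si](CC)(CC)CC)[C@@H](O)[C@H](C)[C@@H](O)[C@@H](OCc1ccccc1)C | intermediate
13 | ethyl (2R,3S,4R,5R,6S)-6-(benzyloxy)-2,4-dimethyl-2,3,5-tris[(triethylsilyl)oxy]heptanoate | CCOC(=O)[C@](C)(O[Si](CC)(CC)CC)[C@@H](O[Si](CC)(CC)CC)[C@H](C)[C@@H](O[Si](CC)(CC)CC)[C@@H](OCc1ccccc1)C | intermediate
14 | diisobutylaluminium ethyl hemiacetal of 15 | CCOC(O[Al](CC(C)C)CC(C)C)[C@](C)(O[Si](CC)(CC)CC)[C@@H](O[Si](CC)(CC)CC)[C@H](C)[C@@H](O[Si](CC)(CC)CC)[C@@H](OCc1ccccc1)C | intermediate (not isolated)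
15 | (2R,3S,4R,5R,6S)-6-(benzyloxy)-2,4-dimethyl-2,3,5-tris[(triethylsilyl)oxy]heptanal | O=C[C@](C)(O[Si](CC)(CC)CC)[C@@H](O[Si](CC)(CC)CC)[C@H](C)[C@@H](O[Si](CC)(CC)CC)[C@@H](OCc1ccccc1)C | intermediate
16 | (R)-4-benzyl-3-propanoyl-1,3-oxazolidin-2-one | CCC(=O)N1[C@H](Cc2ccccc2)COC1=O | starting material
17 | (R)-4-benzyl-3-[(Z)-1-[(dibutylboranyl)oxy]prop-1-en-1-yl]-1,3-oxazolidin-2-one | C/C=C(\OB(CCCC)CCCC)N1[C@H](Cc2ccccc2)COC1=O | intermediate (not isolated)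
18 | O3-dibutylboryl aldolate of 19 | O=C(N1[C@H](Cc2ccccc2)COC1=O)[C@H](C)[C@@H](OB(CCCC)CCCC)[C@](C)(O[Si](CC)(CC)CC)[C@@H](O[Si](CC)(CC)CC)[C@H](C)[C@@H](O[Si](CC)(CC)CC)[C@@H](OCc1ccccc1)C | intermediate (not isolated)
19 | (R)-4-benzyl-3-[(2R,3R,4S,5S,6R,7R,8S)-8-(benzyloxy)-3-hydroxy-2,4,6-trimethyl-4,5,7-tris[(triethylsilyl)oxy]nonanoyl]-1,3-oxazolidin-2-one | O=C(N1[C@H](Cc2ccccc2)COC1=O)[C@H](C)[C@@H](O)[C@](C)(O[Si](CC)(CC)CC)[C@@H](O[Si](CC)(CC)CC)[C@H](C)[C@@H](O[Si](CC)(CC)CC)[C@@H](OCc1ccccc1)C | intermediate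
20 | peroxy acid of 21 | OOC(=O)[C@H](C)[C@@H](O)[C@](C)(O[Si](CC)(CC)CC)[C@@H](O[Si](CC)(CC)CC)[C@H](C)[C@@H](O[Si](CC)(CC)CC)[C@@H](OCc1ccccc1)C | intermediate (not isolated)
21 | (2R,3R,4S,5S,6R,7R,8S)-8-(benzyloxy)-3-hydroxy-2,4,6-trimethyl-4,5,7-tris[(triethylsilyl)oxy]nonanoic acid | OC(=O)[C@H](C)[C@@H](O)[C@](C)(O[Si](CC)(CC)CC)[C@@H](O[Si](CC)(CC)CC)[C@H](C)[C@@H](O[Si](CC)(CC)CC)[C@@H](OCc1ccccc1)C | intermediate
22 | triethylsilyl ester of 23 | CC[Si](CC)(CC)OC(=O)[C@H](C)[C@@H](O[Si](CC)(CC)CC)[C@](C)(O[Si](CC)(CC)CC)[C@@H](O[Si](CC)(CC)CC)[C@H](C)[C@@H](O[Si](CC)(CC)CC)[C@@H](OCc1ccccc1)C | intermediate (not isolated)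
23 | (2R,3R,4R,5S,6R,7R,8S)-8-(benzyloxy)-2,4,6-trimethyl-3,4,5,7-tetrakis[(triethylsilyl)oxy]nonanoic acid | OC(=O)[C@H](C)[C@@H](O[Si](CC)(CC)CC)[C@](C)(O[Si](CC)(CC)CC)[C@@H](O[Si](CC)(CC)CC)[C@H](C)[C@@H](O[Si](CC)(CC)CC)[C@@H](OCc1ccccc1)C | intermediate
24 | (2R,3R,4R,5S,6R,7R,8S)-8-hydroxy-2,4,6-trimethyl-3,4,5,7-tetrakis[(triethylsilyl)oxy]nonanoic acid | OC(=O)[C@H](C)[C@@H](O[Si](CC)(CC)CC)[C@](C)(O[Si](CC)(CC)CC)[C@@H](O[Si](CC)(CC)CC)[C@H](C)[C@@H](O[Si](CC)(CC)CC)[C@@H](O)C | intermediate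
25 | mixed anhydride of 24 and 2-methyl-6-nitrobenzoic acid | Cc1cccc([N+](=O)[O-])c1C(=O)OC(=O)[C@H](C)[C@@H](O[Si](CC)(CC)CC)[C@](C)(O[Si](CC)(CC)CC)[C@@H](O[Si](CC)(CC)CC)[C@H](C)[C@@H](O[Si](CC)(CC)CC)[C@@H](O)C | intermediate (not isolated)
26 | (3R,4R,5R,6S,7R,8R,9S)-3,5,7,9-tetramethyl-4,5,6,8-tetrakis[(triethylsilyl)oxy]oxonan-2-one | CC[Si](CC)(CC)O[C@@H]1[C@@H](C)[C@H](O[Si](CC)(CC)CC)[C@@](C)(O[Si](CC)(CC)CC)[C@H](O[Si](CC)(CC)CC)[C@@H](C)C(=O)O[C@H]1C | intermediate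
27 | (3R,4R,5R,6S,7R,8R,9S)-8-hydroxy-3,5,7,9-tetramethyl-4,5,6-tris[(triethylsilyl)oxy]oxonan-2-one | O[C@@H]1[C@@H](C)[C@H](O[Si](CC)(CC)CC)[C@@](C)(O[Si](CC)(CC)CC)[C@H](O[Si](CC)(CC)CC)[C@@H](C)C(=O)O[C@H]1C | intermediate
28 | pentanal | CCCCC=O | starting material
29 | methyl propiolate | C#CC(=O)OC | starting material
30 | methyl 3-(methylzincio)propiolate | C[Zn]C#CC(=O)OC | intermediate (not isolated)
31 | methyl (R)-4-hydroxyoct-2-ynoate | CCCC[C@@H](O)C#CC(=O)OC | intermediate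
32 | methyl (R)-4-[(triethylsilyl)oxy]oct-2-ynoate | CCCC[C@@H](O[Si](CC)(CC)CC)C#CC(=O)OC | intermediate
33 | (R)-4-[(triethylsilyl)oxy]oct-2-ynoic acid | CCCC[C@@H](O[Si](CC)(CC)CC)C#CC(=O)O | intermediate
34 | O-acylisourea of 33 with DIC | CCCC[C@@H](O[Si](CC)(CC)CC)C#CC(=O)OC(=NC(C)C)NC(C)C | intermediate (not isolated)
35 | (3R,4R,5R,6S,7R,8R,9S)-3,5,7,9-tetramethyl-2-oxo-4,5,6-tris[(triethylsilyl)oxy]oxonan-8-yl (R)-4-[(triethylsilyl)oxy]oct-2-ynoate | CCCC[C@@H](O[Si](CC)(CC)CC)C#CC(=O)O[C@@H]1[C@@H](C)[C@H](O[Si](CC)(CC)CC)[C@@](C)(O[Si](CC)(CC)CC)[C@H](O[Si](CC)(CC)CC)[C@@H](C)C(=O)O[C@H]1C | intermediate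
36 | (3R,4R,5R,6S,7R,8R,9S)-3,5,7,9-tetramethyl-2-oxo-4,5,6-tris[(triethylsilyl)oxy]oxonan-8-yl (R,Z)-4-[(triethylsilyl)oxy]oct-2-enoate | CCCC[C@@H](O[Si](CC)(CC)CC)/C=C\C(=O)O[C@@H]1[C@@H](C)[C@H](O[Si](CC)(CC)CC)[C@@](C)(O[Si](CC)(CC)CC)[C@H](O[Si](CC)(CC)CC)[C@@H](C)C(=O)O[C@H]1C | intermediate
37 | (3R,4R,5R,6S,7S,8R,9S)-4,5,6-trihydroxy-3,5,7,9-tetramethyl-2-oxooxonan-8-yl (2Z,4R)-4-hydroxyoct-2-enoate | CCCC[C@@H](O)/C=C\C(=O)O[C@@H]1[C@@H](C)[C@H](O)[C@@](C)(O)[C@H](O)[C@@H](C)C(=O)O[C@H]1C | target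

**Totals**
Total step count: 19. Longest linear sequence: 14 steps (1, 2, 5, 6, 7, 8, 9, 10, 11, 12, 13, 17, 18, 19).

**Three steps most likely to fail**

Step 1 (cross-benzoin). Pyruvate can enolise and self-condense, propanal can homo-couple, and the enantioselectivity with a small alkyl ketoester is uncertain. The fallback keeps the same C4–C5 bond but uses a nitronate as the propanoyl-anion equivalent. It sets out from 2: a Cu(II)–bis(oxazoline)/Et3N-catalysed nitroaldol addition of 1-nitropropane gives ethyl (2R)-2-hydroxy-2-methyl-3-nitropentanoate F1 as a C3-epimer mixture. Silylation with TESOTf/2,6-lutidine gives ethyl (2R)-2-methyl-3-nitro-2-[(triethylsilyl)oxy]pentanoate F2. A mild Nef reaction (NaNO2, AcOH, DMSO) converts the secondary nitro group into the ketone, and the fallback comes back to the route at 5.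

Step 12 (nine-membered lactonization). The tetra-silylated seco acid is congested and medium-ring closure competes with oligomerisation. The fallback closes the ring by C2–C3 bond formation instead. It sets out from 15: hydrogenolysis (H2, Pd/C, EtOAc) gives (2R,3S,4R,5R,6S)-6-hydroxy-2,4-dimethyl-2,3,5-tris[(triethylsilyl)oxy]heptanal F3. Acylation of C8-OH with 2-bromopropanoyl bromide/pyridine gives (2S,3R,4R,5S,6R)-4,6-dimethyl-7-oxo-3,5,6-tris[(triethylsilyl)oxy]heptan-2-yl 2-bromopropanoate F4. A SmI2-mediated intramolecular Reformatsky reaction (THF, −78 °C, high dilution) gives (3R,4R,5S,6S,7R,8R,9S)-4-hydroxy-3,5,7,9-tetramethyl-5,6,8-tris[(triethylsilyl)oxy]oxonan-2-one F5. Here the C2/C3 configuration rests on ring control, so the desired diastereomer must be separated. Silylation with TESOTf comes back to the route at 26.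

Step 13 (selective C7 desilylation). The selectivity among four TES ethers rests on sterics alone, and loss of the C5 silyl group would invite translactonization. The fallback drops protecting-group discrimination in favour of site-selective acylation. It sets out from 26: exhaustive desilylation (HF·pyridine) gives (3R,4R,5R,6S,7R,8R,9S)-4,5,6,8-tetrahydroxy-3,5,7,9-tetramethyloxonan-2-one F6. Acylation with 33 (DIC, cat. DMAP, −20 °C) at the only secondary hydroxyl not next to the quaternary C4 gives (3R,4R,5R,6S,7S,8R,9S)-4,5,6-trihydroxy-3,5,7,9-tetramethyl-2-oxooxonan-8-yl (R)-4-[(triethylsilyl)oxy]oct-2-ynoate F7. Lindlar semihydrogenation gives (3R,4R,5R,6S,7S,8R,9S)-4,5,6-trihydroxy-3,5,7,9-tetramethyl-2-oxooxonan-8-yl (R,Z)-4-[(triethylsilyl)oxy]oct-2-enoate F8. Removal of the last TES ether with HF·pyridine comes back to the route at 37.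

**Further compounds**
F1 | step 1 | ethyl (2R)-2-hydroxy-2-methyl-3-nitropentanoate (C3 epimers) | CCOC(=O)[C@](C)(O)C(CC)[N+](=O)[O-]
F2 | step 1 | ethyl (2R)-2-methyl-3-nitro-2-[(triethylsilyl)oxy]pentanoate (C3 epimers) | CCOC(=O)[C@](C)(O[Si](CC)(CC)CC)C(CC)[N+](=O)[O-]
F3 | step 12 | (2R,3S,4R,5R,6S)-6-hydroxy-2,4-dimethyl-2,3,5-tris[(triethylsilyl)oxy]heptanal | O=C[C@](C)(O[Si](CC)(CC)CC)[C@@H](O[Si](CC)(CC)CC)[C@H](C)[C@@H](O[Si](CC)(CC)CC)[C@@H](O)C
F4 | step 12 | (2S,3R,4R,5S,6R)-4,6-dimethyl-7-oxo-3,5,6-tris[(triethylsilyl)oxy]heptan-2-yl 2-bromopropanoate (bromide epimers) | O=C[C@](C)(O[Si](CC)(CC)CC)[C@@H](O[Si](CC)(CC)CC)[C@H](C)[C@@H](O[Si](CC)(CC)CC)[C@@H](OC(=O)C(C)Br)C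
F5 | step 12 | (3R,4R,5S,6S,7R,8R,9S)-4-hydroxy-3,5,7,9-tetramethyl-5,6,8-tris[(triethylsilyl)oxy]oxonan-2-one | CC[Si](CC)(CC)O[C@@H]1[C@@H](C)[C@H](O[Si](CC)(CC)CC)[C@@](C)(O[Si](CC)(CC)CC)[C@H](O)[C@@H](C)C(=O)O[C@H]1C
F6 | step 13 | (3R,4R,5R,6S,7R,8R,9S)-4,5,6,8-tetrahydroxy-3,5,7,9-tetramethyloxonan-2-one | O[C@@H]1[C@@H](C)[C@H](O)[C@@](C)(O)[C@H](O)[C@@H](C)C(=O)O[C@H]1C
F7 | step 13 | (3R,4R,5R,6S,7S,8R,9S)-4,5,6-trihydroxy-3,5,7,9-tetramethyl-2-oxooxonan-8-yl (R)-4-[(triethylsilyl)oxy]oct-2-ynoate | CCCC[C@@H](O[Si](CC)(CC)CC)C#CC(=O)O[C@@H]1[C@@H](C)[C@H](O)[C@@](C)(O)[C@H](O)[C@@H](C)C(=O)O[C@H]1C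
F8 | step 13 | (3R,4R,5R,6S,7S,8R,9S)-4,5,6-trihydroxy-3,5,7,9-tetramethyl-2-oxooxonan-8-yl (R,Z)-4-[(triethylsilyl)oxy]oct-2-enoate | CCCC[C@@H](O[Si](CC)(CC)CC)/C=C\C(=O)O[C@@H]1[C@@H](C)[C@H](O)[C@@](C)(O)[C@H](O)[C@@H](C)C(=O)O[C@H]1C
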